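- The constants I wanted from the earlier runs were two, and I read both in fractions of the electrophile charge.

| flask | electrophile | nucleophile | free base | remark | time |
|---|---|---|---|---|---|
| Friday's | 20 mM | 22 mM | 20 mM | run made earlier |  |
| Tuesday's | 20 mM | 22 mM | 28 mM | run made earlier |  |
| Wednesday's | 20 mM | 22 mM | 44 mM | run made earlier |  |
| Thursday's | 20 mM | 33 mM | 20 mM | run made earlier |  |
| east | 20 mM | 22.0 mM (fed, over 50 min) | 20.0 mM | all else is in the flask from the start; the feed brings no volume worth counting | 1.0 h |
| south-east | 20 mM | 22.0 mM | 20.0 mM | everything together at the start | 1.0 h |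
| south | 20 mM (fed, over 50 min) | 22.0 mM | 20.0 mM | all else is in the flask from the start; the feed brings no volume worth counting | 1.0 h |

| run | time / min | target / % |
|---|---|---|
| Friday's | 3.00 | 23.9 |
| Friday's | 10.0 | 35.5 |
| Friday's | 15.0 | 35.5 |
| Friday's | 25.0 | 33.1 |
| Friday's | 40.0 | 30.7 |
| Friday's | 50.0 | 28.3 |
| Friday's | 60.0 | 27.5 |
| Tuesday's | 2.00 | 18.5 |
| Tuesday's | 6.00 | 32.2 |
| Tuesday's | 10.0 | 35.5 |
| Tuesday's | 15.0 | 35.0 |
| Tuesday's | 20.0 | 34.0 |
| Tuesday's | 30.0 | 32.8 |
| Tuesday's | 40.0 | 30.8 |
| Wednesday's | 5.00 | 31.1 |
| Wednesday's | 10.0 | 35.9 |
| Wednesday's | 15.0 | 36.2 |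
| Wednesday's | 20.0 | 35.2 |
| Wednesday's | 25.0 | 34.1 |
| Wednesday's | 30.0 | 33.5 |
| Wednesday's | 40.0 | 31.7 |
| Thursday's | 3.00 | 34.9 |
| Thursday's | 10.0 | 52.1 |
| Thursday's | 15.0 | 52.7 |
| Thursday's | 25.0 | 53.7 |
| Thursday's | 40.0 | 53.2 |

(each reading ± 0.5 percentage points)

- the earlier runs were read with a standard deviation of 0.5 percentage points

* the best flask by amount of target, in percent of the electrophile charged; "all alike" if 1.5 percentage points covers them all (east / south-east / south / all alike)
* amount of target at the end, in percent of the electrophile charged, east
* amount of target at the end, in percent of the electrophile charged, south-east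
* amount of target at the end, in percent of the electrophile charged, south

- My rule of thumb was that the peak follows the nucleophile. Friday's peak reading of 35.5%, over a nucleophile charge of 1.10 of the electrophile charge, gave 0.323. Thursday's 53.7%, over 1.65, gave 0.325. I called this ratio the return, peak target per unit of nucleophile charged, a yield on the nucleophile.
- Wednesday's flask, with 2.20 times Friday's free base, read 36.2% at its peak, 0.7 points above Friday's reading.
- The second constant was the fade, an empirical slope of the logarithm of target, read from the fall after the peak. Friday's target went from 35.5% at 15.0 min to 27.5% at 60.0 min, which gave 0.00567 min⁻¹. Thursday's target did not fall, reading 52.7% and then 53.2%, so I took the fade to need electrophile left over.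
- The rule has a border. It was read in Friday's flask, whose highest reading was reached by 15.0 min, and in Thursday's, whose highest reading stood at 25.0 min, but the feeds last twice the later of these, so in a fed flask target is born across the feed, not at one moment.
- I therefore replaced the birth curve by its mean. In east, where nucleophile is fed into the whole electrophile charge, the mean parcel of target fades for 35.0 min, which gave 29.1%. The mean costs little error, since the fade over the feed, 0.284, is less than one.
- In south, where electrophile is fed, I assumed that fading began when the feed ended, 10.0 min before the reading, which gave 33.5%. South-east repeats Friday's flask, so I took 27.5%. My best flask was south.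
- The forecast named east, with east 30%, south-east 27.5% and south 4.5%, holding for south that “nucleophile mostly dies before electrophile arrives”.
- The flasks gave east 25.6%, south-east 27.6% and south 33.3%, so south was best.

    electrophile + nucleophile → acid set free + target (k = 6.50 L mol⁻¹ min⁻¹)
    nucleophile + acid set free ⇌ protonated nucleophile, settled at all times (K = 33000 L mol⁻¹)
    acid set free + free base ⇌ salt of the base (K = 330 L mol⁻¹, k = 38.0 L mol⁻¹ min⁻¹)
    acid set free → by-product carried off (k = 0.0220 min⁻¹)
    electrophile + target → side product (k = 2.90 L mol⁻¹ min⁻¹)

- South stood at 35.7% at the end of its feed, where the return times the nucleophile charge gives 35.5%. My east stood 3.5 points above its result. The neighbour of south, charged with 13 mM of nucleophile, that is 0.650 of the electrophile charge, reckons by the same return and the same fade to 19.8%. That neighbour held 45.4% of electrophile at the end, and its target stood at 16.3%.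

The earlier runs and the new flask come from a simulation for substances that don't exist; scatter was added.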